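**Plan**
Cuts: first the C3–O acyl bond (diol 10 + Z-acid 17). Then three late oxygenations are removed (C11–O with the C6=C7 shift, C3–O, C8=O) back to (+)-aristolochene 5. Finally C6–C7, C5–C10 and C5–CH3 of 5 are cut back to acyclic farnesyl diphosphate 3.
Enabling feature: ring A (C1–C5, C10) and ring B (C5–C10) carry cis methyls on C4 and C5, the C9=C10 alkene and a three-carbon branch on C7. This is the eremophilane framework of 5 in the same absolute sense, and a single sesquiterpene cyclase folds 3 into it.
Forward order: C6–C7 closes a ten-membered ring and the transannular C5–C10 bond divides it into rings A and B in the same step. Then C8 is oxidised, the side-chain alkene is moved to C7=C11, C3 is hydroxylated, an ene reaction puts oxygen on C11, and the acyl group goes on last.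
Stereochemistry: C4 and C5 come from the cyclase (C7 too, but it is erased later). C3 comes from retentive enzymatic hydroxylation of the equatorial C–H. The Z alkene comes from chelate-controlled anti-carbomagnesiation of propargyl alcohol and retentive C–S coupling.

Key step: step 3

Assumption: eremophilane numbering is used for all bicyclic compounds and for the carbons of 3 and 4 that become them, 3 is isolated as its tris-ammonium salt but drawn and balanced as the free acid, and the CYP102A1 variant of step 6 is taken to be found by screening a terpene-hydroxylating variant panel.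

Step 1
Reactants: 1 (2E,6E)-farnesol
Product: 2 (2E,6E)-farnesyl bromide
Conditions: PBr3 (0.4 equiv), Et2O, −10 to 0 °C; used crude
Reagents that add atoms: phosphorus tribromide, BrP(Br)Br
Why: SN2-type bromination of a primary allylic alcohol through its phosphite ester at low temperature is the standard access to farnesyl bromide and leaves both E alkenes untouched and the allyl system untransposed.

Step 2
Reactants: 2 (2E,6E)-farnesyl bromide
Product: 3 (2E,6E)-farnesyl diphosphate
Conditions: (Bu4N)3HP2O7 (2 equiv), MeCN, 0 °C to rt; Dowex 50WX8 (NH4+ form), aq NH4HCO3; cellulose chromatography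
Reagents that add atoms: tris(tetrabutylammonium) hydrogen diphosphate, CCCC[N+](CCCC)(CCCC)CCCC.CCCC[N+](CCCC)(CCCC)CCCC.CCCC[N+](CCCC)(CCCC)CCCC.OP(=O)([O-])OP(=O)([O-])[O-]
Why: SN2 displacement of the primary allylic bromide by the poorly solvated diphosphate anion in a dipolar aprotic solvent is the established chemical diphosphorylation of prenyl halides, and cation exchange then gives the enzyme-compatible ammonium salt.

Step 3
Reactants: 3 (2E,6E)-farnesyl diphosphate
Product: 5 (+)-aristolochene, via germacrene A 4 (not isolated)
Conditions: recombinant aristolochene synthase (Aspergillus terreus, from E. coli), MgCl2 (5 mM), Tris-HCl pH 7.5, 2-mercaptoethanol, glycerol, pentane overlay, 30 °C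
Reagents that add atoms: none
Why: Mg2+-assisted loss of diphosphate from 3 gives the farnesyl cation, whose distal trisubstituted alkene attacks the allylic terminus to form C6–C7 (ten-membered ring, exo mode because C11 stays outside the ring and carries the tertiary cation), and loss of a methyl proton from that cation leaves enzyme-bound (S)-germacrene A 4. Reprotonation of 4 at C1 places a tertiary cation on C10, C5 of the C4=C5 alkene captures it across the ring (C5–C10 bond, 6-endo as seen from ring A and 6-exo as seen from ring B), and the resulting C4 eudesmyl cation is discharged by a hydride shift from C5 to C4, a methyl shift from C10 to C5 and loss of a C9 proton, which gives 5. The reaction type is the class 1 terpene-synthase cation–olefin polycyclisation with Wagner–Meerwein shifts, and this conversion is the native reaction of the enzyme. C7 is set by the alkene face that the folded chain offers to C6 in the first closure; C4 and C5 are set because the chair–chair fold of 4 gives a trans-fused cation in which hydride and methyl migrate suprafacially, antiperiplanar to each other and on opposite faces, so that both methyls end on the same face. The step needs closure onto the distal alkene instead of the central one and a complete cascade instead of early proton loss: the E,E geometry and the 1,5-spacing of the trisubstituted alkenes of 3 let every bond form through a tertiary cation without prior allylic isomerisation, while the aromatic-lined pocket and the retained diphosphate decide where protons leave and return.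

Step 4
Reactants: 5 (+)-aristolochene
Product: 6 (4S,5R,7S)-eremophila-9,11-dien-8-one
Conditions: Rh2(cap)4 (dirhodium tetracaprolactamate, 1 mol %), t-BuOOH (70 % aq, 5 equiv), K2CO3 (0.5 equiv), CH2Cl2, rt
Reagents that add atoms: tert-butyl hydroperoxide, CC(C)(C)OO
Why: In this radical allylic oxidation by tert-butylperoxyl radicals, hydrogen is taken from the ring CH2 next to the CH= terminus (C8) and the allyl radical is oxidised at that less hindered end to the beta,beta-disubstituted enone, the same site preference that turns valencene into nootkatone, while the 1,1-disubstituted isopropenyl group and C4, C5 and C7 are left alone.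

Step 5
Reactants: 6 (4S,5R,7S)-eremophila-9,11-dien-8-one
Product: 7 (4S,5R)-eremophila-7(11),9-dien-8-one (dehydrofukinone)
Conditions: NaOMe (0.1 equiv), MeOH, N2, rt
Reagents that add atoms: none
Why: Base-mediated alkene isomerisation through the C7 dienolate and reprotonation at C12 moves the double bond into conjugation as the tetrasubstituted 7(11)-ene, the thermodynamic sink known from the petasin–isopetasin pair, which erases C7 on purpose, merges any C7 epimer or early-isomerised material from step 4 and does not touch C4 or C5.

Step 6
Reactants: 7 (4S,5R)-eremophila-7(11),9-dien-8-one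
Product: 8 (3R,4R,5R)-3-hydroxyeremophila-7(11),9-dien-8-one (isopetasol)
Conditions: CYP102A1 variant (clarified E. coli lysate), NADP+ (cat.), phosphite dehydrogenase, Na2HPO3, air, potassium phosphate buffer pH 8.0, 2 % DMSO, 25 °C
Reagents that add atoms: dioxygen, O=O
Why: Cytochrome P450 hydroxylation (hydrogen abstraction and oxygen rebound with retention), well known for ring A methylenes of decalin terpenoids, meets a substrate whose alkenes are all conjugated and electron-poor and whose C8 carbonyl anchors the far end, so the distal end of ring A is presented and there the equatorial C3–H is exposed whereas the axial one is screened by the syn-axial C5 methyl, which should give the 3R alcohol trans to the C4 methyl.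

Step 7
Reactants: 8 (3R,4R,5R)-3-hydroxyeremophila-7(11),9-dien-8-one
Product: 10 (3R,4R,5R)-3,11-dihydroxyeremophila-6,9-dien-8-one, via 11-hydroperoxide 9 (not isolated)
Conditions: O2, tetraphenylporphyrin (1 mol %), visible light (>450 nm), CH2Cl2, 0 °C; then PPh3 (1.1 equiv), 0 °C to rt
Reagents that add atoms: dioxygen, O=O
Why: The Schenck ene reaction of singlet oxygen takes place at the only s-cis enone of 8 (the endocyclic C9=C10 enone is s-trans and inert), the geminal effect of the carbonyl directs hydrogen abstraction to the branch on the alpha carbon (axial H6 on the face away from the C5 methyl) so that oxygen ends on C11 and the alkene moves to C6=C7 as in pulegone-type isopropylidene ketones, and PPh3 then reduces the O–O bond without touching the dienone or creating a stereocentre.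

Step 8
Reactants: 11 propargyl alcohol
Product: 13 (Z)-3-iodo-2-methylprop-2-en-1-ol, via vinylmagnesium alkoxide 12 (not isolated)
Conditions: MeMgBr (3 equiv), CuI (10 mol %), THF/Et2O, −10 °C to rt; then I2, −10 °C; aqueous work-up
Reagents that add atoms: methylmagnesium bromide, C[Mg]Br; iodine, II
Why: In the copper-catalysed carbomagnesiation of a propargylic alkoxide the magnesium alkoxide enforces net anti addition, with methyl going to C2 and magnesium to C3 inside a five-membered chelate, and iodinolysis with retention fixes iodine cis to CH2OH.

Step 9
Reactants: 13 (Z)-3-iodo-2-methylprop-2-en-1-ol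
Product: 15 (Z)-3-iodo-2-methylprop-2-enoic acid, via Z-iodoenal 14 (not isolated)
Conditions: TEMPO (7 mol %), NaClO2 (2 equiv), NaOCl (2 mol %), MeCN/sodium phosphate buffer pH 6.7, 35 °C
Reagents that add atoms: sodium chlorite, [Na+].[O-]Cl=O
Why: In the TEMPO/chlorite oxidation of a primary alcohol at near-neutral pH the oxoammonium salt makes the enal and chlorite takes it on at once in a Pinnick-type step, so the Z-enal has little time to isomerise and the vinyl iodide is untouched.

Step 10
Reactants: 15 (Z)-3-iodo-2-methylprop-2-enoic acid, 16 sodium methanethiolate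
Product: 17 (Z)-2-methyl-3-(methylsulfanyl)prop-2-enoic acid
Conditions: 16 (2.1 equiv), CuI (10 mol %), DMF, rt to 40 °C; cold 1 M HCl
Reagents that add atoms: none
Why: This Ullmann-type C(sp2)–S coupling, the vinylic counterpart of the Hurtley reaction, has the cis carboxylate hold copper next to the C–I bond, proceeds with retention of alkene geometry, and yields a carboxylate that is too poor an acceptor for thiolate addition–elimination to scramble the Z alkene.

Step 11
Reactants: 10 (3R,4R,5R)-3,11-dihydroxyeremophila-6,9-dien-8-one, 17 (Z)-2-methyl-3-(methylsulfanyl)prop-2-enoic acid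
Product: 19 (3R,4R,5R)-11-hydroxy-8-oxoeremophila-6,9-dien-3-yl (Z)-2-methyl-3-(methylsulfanyl)prop-2-enoate, via mixed anhydride 18 (not isolated)
Conditions: 17, 2,4,6-trichlorobenzoyl chloride (1.1 equiv), Et3N, toluene, 0 °C to rt; then 10, DMAP (0.3 equiv), 0 °C to rt
Reagents that add atoms: 2,4,6-trichlorobenzoyl chloride, O=C(Cl)c1c(Cl)cc(Cl)cc1Cl (its aroyl group is carried by 18 only and is absent from 19)
Why: In the Yamaguchi esterification DMAP transfers the less hindered acyl group of 18 to the equatorial secondary C3–OH, the tertiary C11–OH is too hindered to compete, C3 keeps its configuration because only its O–H bond is broken, and low temperature with little DMAP limits Z to E leakage of the acyl group.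

**Compound list**
1 | (2E,6E)-farnesol | CC(C)=CCC/C(C)=C/CC/C(C)=C/CO | starting material
2 | (2E,6E)-farnesyl bromide | CC(C)=CCC/C(C)=C/CC/C(C)=C/CBr | intermediate
3 | (2E,6E)-farnesyl diphosphate (free-acid form of the tris-ammonium salt) | CC(C)=CCC/C(C)=C/CC/C(C)=C/COP(=O)(O)OP(=O)(O)O | intermediate
4 | (S)-germacrene A (enzyme-bound) | C/C1=C\CC/C(C)=C/C[C@H](CC1)C(C)=C | intermediate
5 | (+)-aristolochene, (4S,5R,7S)-eremophila-9,11-diene | C[C@H]1CCCC2=CC[C@@H](C[C@]12C)C(C)=C | intermediate
6 | (4S,5R,7S)-eremophila-9,11-dien-8-one | C[C@H]1CCCC2=CC(=O)[C@@H](C[C@]12C)C(C)=C | intermediate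
7 | (4S,5R)-eremophila-7(11),9-dien-8-one (dehydrofukinone) | C[C@H]1CCCC2=CC(=O)C(=C(C)C)C[C@]12C | intermediate
8 | (3R,4R,5R)-3-hydroxyeremophila-7(11),9-dien-8-one (isopetasol) | O[C@@H]1CCC2=CC(=O)C(=C(C)C)C[C@]2(C)[C@H]1C | intermediate
9 | (3R,4R,5R)-11-hydroperoxy-3-hydroxyeremophila-6,9-dien-8-one | O[C@@H]1CCC2=CC(=O)C(C(C)(C)OO)=C[C@]2(C)[C@H]1C | intermediate
10 | (3R,4R,5R)-3,11-dihydroxyeremophila-6,9-dien-8-one | O[C@@H]1CCC2=CC(=O)C(C(C)(C)O)=C[C@]2(C)[C@H]1C | intermediate
11 | propargyl alcohol | C#CCO | starting material
12 | (Z)-3-(bromomagnesio)-2-methylprop-2-en-1-olate bromomagnesium salt | C/C(CO[Mg]Br)=C/[Mg]Br | intermediate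
13 | (Z)-3-iodo-2-methylprop-2-en-1-ol | C/C(CO)=C/I | intermediate
14 | (Z)-3-iodo-2-methylprop-2-enal | C/C(C=O)=C/I | intermediate
15 | (Z)-3-iodo-2-methylprop-2-enoic acid | C/C(C(=O)O)=C/I | intermediate
16 | sodium methanethiolate | C[S-].[Na+] | starting material
17 | (Z)-2-methyl-3-(methylsulfanyl)prop-2-enoic acid | CS/C=C(/C)C(=O)O | intermediate
18 | (Z)-2-methyl-3-(methylsulfanyl)prop-2-enoic 2,4,6-trichlorobenzoic anhydride | CS/C=C(/C)C(=O)OC(=O)c1c(Cl)cc(Cl)cc1Cl | intermediate
19 | (3R,4R,5R)-11-hydroxy-8-oxoeremophila-6,9-dien-3-yl (Z)-2-methyl-3-(methylsulfanyl)prop-2-enoate (CNP0150028.1) | CS/C=C(/C)C(=O)O[C@@H]1CCC2=CC(=O)C(C(C)(C)O)=C[C@]2(C)[C@H]1C | target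

Total step count: 11. Longest linear sequence: 8 steps (steps 1–7 and 11). The acid 17 is made in a 3-step branch (steps 8–10).

**Steps most likely to fail**

Step 6. Oxygen may be delivered to the wrong C–H bond (allylic C1, C2 or the C12/C13 methyls), or turnover may stay too low for preparative work. The fallback replaces the enzyme by small-molecule C–H oxidation and sets out from 7.
- Photooxygenation under the conditions of step 7 should give (4S,5S)-11-hydroperoxyeremophila-6,9-dien-8-one F1. After PPh3 this becomes (4S,5S)-11-hydroxyeremophila-6,9-dien-8-one F2, in which both alkenes are electron-poor.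
- [Fe((S,S)-PDP)(MeCN)2](SbF6)2 (PDP = N,N'-bis(2-pyridylmethyl)-2,2'-bipyrrolidine) with H2O2 and AcOH in MeCN should then oxidise the methylene group farthest from the dienone. The product is (4R,5R)-11-hydroxyeremophila-6,9-diene-3,8-dione F3, whose C4 methyl stays equatorial.
- LiBH(s-Bu)3 (2 equiv, THF, −78 °C) attacks the saturated ketone from the equatorial side, because the axial path is closed by the C5 methyl. It should give the axial alcohol (3S,4R,5R)-3,11-dihydroxyeremophila-6,9-dien-8-one F4.
- Mitsunobu esterification of F4 with 17 (PPh3, DIAD, toluene, 0 °C to rt) inverts C3 without activating the acid and comes back to the route at 19.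

Step 7. Hydrogen may be abstracted from the C12/C13 methyls instead of C6, so that oxygen ends on C7. The cross-conjugated dienone may also degrade under irradiation. The fallback avoids singlet oxygen and sets out from 8.
- mCPBA/NaHCO3 in CH2Cl2 at 0 °C should epoxidise the most electron-rich alkene from the face opposite the C5 methyl. The product is (3R,4R,5R,7S)-7,11-epoxy-3-hydroxyeremophil-9-en-8-one F5, whose C7 configuration is of no consequence.
- SmI2 in THF/MeOH at −90 °C cleaves the C7–O bond alpha to the ketone. The product is (3R,4R,5R,7S)-3,11-dihydroxyeremophil-9-en-8-one F6.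
- Dehydrogenation with DDQ in dioxane at 80 °C under neutral conditions (the mode that turns 4-en-3-ones into 1,4-dien-3-ones) introduces C6=C7 and comes back to the route at 10.

Step 11. The push–pull acyl group may isomerise from Z to E while it is activated, or acylation next to the C4 methyl may be too slow. The fallback attaches a configurationally robust acyl group first, forms the C–S bond last, and sets out from 10 and 15.
- 15 is converted with 1-chloro-N,N,2-trimethylprop-1-en-1-amine in CH2Cl2 into (Z)-3-iodo-2-methylprop-2-enoyl chloride F7.
- F7 acylates the C3–OH of 10 in pyridine/CH2Cl2 at 0 °C. The product is (3R,4R,5R)-11-hydroxy-8-oxoeremophila-6,9-dien-3-yl (Z)-3-iodo-2-methylprop-2-enoate F8.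
- One equivalent of 16 in THF at −40 °C then replaces iodide by addition–elimination with retention. The irreversible loss of iodide drains any reversible thiolate addition to the hindered dienone, and the sequence comes back to the route at 19.

**Further compounds**
F1 | step 6 | (4S,5S)-11-hydroperoxyeremophila-6,9-dien-8-one | C[C@H]1CCCC2=CC(=O)C(C(C)(C)OO)=C[C@]12C
F2 | step 6 | (4S,5S)-11-hydroxyeremophila-6,9-dien-8-one | C[C@H]1CCCC2=CC(=O)C(C(C)(C)O)=C[C@]12C
F3 | step 6 | (4R,5R)-11-hydroxyeremophila-6,9-diene-3,8-dione | C[C@H]1C(=O)CCC2=CC(=O)C(C(C)(C)O)=C[C@]12C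
F4 | step 6 | (3S,4R,5R)-3,11-dihydroxyeremophila-6,9-dien-8-one | O[C@H]1CCC2=CC(=O)C(C(C)(C)O)=C[C@]2(C)[C@H]1C
F5 | step 7 | (3R,4R,5R,7S)-7,11-epoxy-3-hydroxyeremophil-9-en-8-one | O[C@@H]1CCC2=CC(=O)[C@]3(OC3(C)C)C[C@]2(C)[C@H]1C
F6 | step 7 | (3R,4R,5R,7S)-3,11-dihydroxyeremophil-9-en-8-one | O[C@@H]1CCC2=CC(=O)[C@H](C(C)(C)O)C[C@]2(C)[C@H]1C
F7 | step 11 | (Z)-3-iodo-2-methylprop-2-enoyl chloride | C/C(C(=O)Cl)=C/I
F8 | step 11 | (3R,4R,5R)-11-hydroxy-8-oxoeremophila-6,9-dien-3-yl (Z)-3-iodo-2-methylprop-2-enoate | I/C=C(/C)C(=O)O[C@@H]1CCC2=CC(=O)C(C(C)(C)O)=C[C@]2(C)[C@H]1C
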